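The route disconnects both C-prenyl groups, C8–CH2 on ring A and C2'–CH2 on ring B, back to allyl ethers on the phenolic oxygens O5 and O3' of an intact (2S)-flavanone. The key step exploits that C2' is ortho to O3' and C8 is para to O5, the oxygen chelated to the C4 carbonyl. One lanthanide-catalysed heating moves a 1,1-dimethylallyl group from O3' to C2' (aromatic Claisen) and a prenyl group from O5 via C6 to C8 (Claisen–Cope), closing no ring and freeing 3'-OH and 5-OH. The precursor is (2S)-5-O-prenyl-3'-O-(1,1-dimethylallyl)-7,4'-bis-O-MOM-eriodictyol, assembled by asymmetric conjugate arylation of a chromone with an arylboronic acid that already carries the tertiary allyl ether.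

Key step: step 10

Assumption: the facial sense of the rhodium-catalysed arylation of the chromone is taken to follow the quadrant model established for cyclic enones, under which the (S)-configured biaryl bisphosphine should give the (2S)-flavanone; the configuration of 17 is to be checked and the antipodal ligand used if the sense proves opposite.

Design remark: the triple bond of the ring B ether is reduced before any organometallic step, so neither the organolithium nor the rhodium catalyst meets a terminal alkyne, and the 3'-OH is later methylated with a diazoalkane and only a weak amine base because C2 is base-labile.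

Step 1
Reactants: 1 phloroacetophenone (2,4,6-trihydroxyacetophenone)
Product: 2 monoprotected ketone 1-[2,6-dihydroxy-4-(methoxymethoxy)phenyl]ethanone
Conditions: MOMCl (1.05 equiv), i-Pr2NEt (1.2 equiv), CH2Cl2/THF, 0 °C
Reagents that add atoms: chloromethyl methyl ether (MOMCl), COCCl
Why: The 4-hydroxyl is the only one not hydrogen-bonded to the acetyl carbonyl and is the most acidic, so one equivalent of the α-chloro ether with a hindered amine base should alkylate it selectively (Williamson-type O-alkylation).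

Step 2
Reactants: 2 monoprotected ketone 1-[2,6-dihydroxy-4-(methoxymethoxy)phenyl]ethanone; 3 prenyl bromide (1-bromo-3-methylbut-2-ene)
Product: 4 prenyl ether 1-[2-hydroxy-4-(methoxymethoxy)-6-(3-methylbut-2-enyloxy)phenyl]ethanone
Conditions: 3 (1.0 equiv), K2CO3 (1.5 equiv), acetone, 50 °C
Reagents that add atoms: none
Why: The two remaining hydroxyls are equivalent and Williamson mono-O-alkylation should stop after one prenyl group, because the hydroxyl left over is locked in a strong hydrogen bond to the acetyl carbonyl, while carbonate in acetone favours O- over C-prenylation.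

Step 3
Reactants: 4 prenyl ether 1-[2-hydroxy-4-(methoxymethoxy)-6-(3-methylbut-2-enyloxy)phenyl]ethanone
Product: 6 chromone 7-(methoxymethoxy)-5-(3-methylbut-2-enyloxy)-4H-chromen-4-one, via enaminone 5 (not isolated)
Conditions: DMF-DMA (3 equiv), PhMe, 90 °C; concentrate; then AcOH (5 equiv), CH2Cl2, 40 °C
Reagents that add atoms: N,N-dimethylformamide dimethyl acetal (DMF-DMA), COC(OC)N(C)C
Why: Condensation of the methyl ketone with the amide acetal gives the enaminone, and mild acid then triggers 6-endo oxa-Michael addition of the free ortho phenol and loss of dimethylamine (enaminone route to chromones) under conditions that the MOM acetal and the prenyl ether tolerate.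

Step 4
Reactants: 7 bromosalicylaldehyde (5-bromo-2-hydroxybenzaldehyde)
Product: 8 MOM ether 5-bromo-2-(methoxymethoxy)benzaldehyde
Conditions: MOMCl (1.3 equiv), i-Pr2NEt (1.6 equiv), CH2Cl2, 0 °C → rt
Reagents that add atoms: chloromethyl methyl ether (MOMCl), COCCl
Why: Williamson-type O-alkylation of the acidic salicylaldehyde phenol masks the oxygen para to bromine (the future O4') and so differentiates it from the oxygen unveiled in step 5.

Step 5
Reactants: 8 MOM ether 5-bromo-2-(methoxymethoxy)benzaldehyde
Product: 10 phenol 5-bromo-2-(methoxymethoxy)phenol, via aryl formate 9 (not isolated)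
Conditions: mCPBA (1.3 equiv), CH2Cl2, rt; aq. NaHCO3 wash; then K2CO3 (cat.), MeOH, rt
Reagents that add atoms: meta-chloroperoxybenzoic acid (mCPBA), OOC(=O)c1cccc(Cl)c1
Why: Baeyer–Villiger (Dakin-type) oxidation of the electron-rich ortho-alkoxybenzaldehyde should proceed with aryl migration to the aryl formate, which mild methanolysis cleaves to the phenol meta to bromine, the MOM acetal being stable to the weakly acidic peracid and to carbonate.

Step 6
Reactants: 10 phenol 5-bromo-2-(methoxymethoxy)phenol; 11 tertiary propargyl chloride 3-chloro-3-methylbut-1-yne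
Product: 12 propargyl ether 4-bromo-1-(methoxymethoxy)-2-(2-methylbut-3-yn-2-yloxy)benzene
Conditions: 11 (1.3 equiv), DBU (1.5 equiv), CuCl2·2H2O (1 mol %), MeCN, 0 °C → rt
Reagents that add atoms: none
Why: Copper-catalysed propargylic substitution of the tertiary chloride by the phenoxide (through a copper acetylide that ionises to an allenylidene-type electrophile) is the standard way to aryl 1,1-dimethylpropargyl ethers and tolerates an ortho alkoxy group.

Step 7
Reactants: 12 propargyl ether 4-bromo-1-(methoxymethoxy)-2-(2-methylbut-3-yn-2-yloxy)benzene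
Product: 13 tertiary allyl ether 4-bromo-1-(methoxymethoxy)-2-(2-methylbut-3-en-2-yloxy)benzene
Conditions: H2 (1 atm), Pd/CaCO3 poisoned with Pb(OAc)2, quinoline, EtOAc, rt, stopped after one equivalent of H2
Reagents that add atoms: none
Why: Lindlar semi-hydrogenation should add one equivalent of hydrogen to the terminal alkyne without hydrogenolysis of the aryl bromide, and doing it here keeps an acidic alkyne C–H and a carbometalation-prone triple bond out of the organolithium and rhodium steps.

Step 8
Reactants: 13 tertiary allyl ether 4-bromo-1-(methoxymethoxy)-2-(2-methylbut-3-en-2-yloxy)benzene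
Product: 16 boronic acid [4-(methoxymethoxy)-3-(2-methylbut-3-en-2-yloxy)phenyl]boronic acid, via aryllithium 14 (not isolated), via lithium arylborate 15 (not isolated)
Conditions: n-BuLi (1.05 equiv), THF, −78 °C; B(Oi-Pr)3, −78 → 0 °C; aq. NH4Cl; kept cold
Reagents that add atoms: triisopropyl borate, CC(C)OB(OC(C)C)OC(C)C; water, O
Why: Bromine–lithium exchange at −78 °C is far faster than ortho-lithiation next to the MOM ether, and trapping with the borate ester followed by near-neutral hydrolysis gives the boronic acid without heat or strong acid, so the tertiary allyl ether should survive.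

Step 9
Reactants: 6 chromone 7-(methoxymethoxy)-5-(3-methylbut-2-enyloxy)-4H-chromen-4-one; 16 boronic acid [4-(methoxymethoxy)-3-(2-methylbut-3-en-2-yloxy)phenyl]boronic acid
Product: 17 flavanone (2S)-7-(methoxymethoxy)-2-[4-(methoxymethoxy)-3-(2-methylbut-3-en-2-yloxy)phenyl]-5-(3-methylbut-2-enyloxy)chroman-4-one
Conditions: 16 (2 equiv), [Rh(OH)(cod)]2 (2.5 mol %), (S)-MeO-F12-BIPHEP [(S)-2,2'-bis[bis(3,4,5-trifluorophenyl)phosphino]-6,6'-dimethoxy-1,1'-biphenyl] (5.5 mol %), PhMe/H2O 10:1, 30 °C
Reagents that add atoms: none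
Why: Transmetalation of 16 to the rhodium hydroxide, enantioface-selective insertion of the chromone C2=C3 bond into the aryl–rhodium bond within the pocket of the electron-poor biaryl bisphosphine and protonolysis of the rhodium enolate by water (Hayashi–Miyaura asymmetric conjugate arylation of chromones) should set C2 as (S) under near-neutral conditions too mild for either allyl ether to rearrange.

Step 10
Reactants: 17 flavanone (2S)-7-(methoxymethoxy)-2-[4-(methoxymethoxy)-3-(2-methylbut-3-en-2-yloxy)phenyl]-5-(3-methylbut-2-enyloxy)chroman-4-one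
Product: 22 bis-C-prenyl diphenol (2S)-5-hydroxy-2-[3-hydroxy-4-(methoxymethoxy)-2-(3-methylbut-2-enyl)phenyl]-7-(methoxymethoxy)-8-(3-methylbut-2-enyl)chroman-4-one, via ring A C6 dienone 18 (not isolated), via ring A C8 dienone 19 (not isolated), via mono-rearranged 8-prenyl phenol 20 (not isolated), via ring B dienone 21 (not isolated)
Conditions: Eu(fod)3 (15 mol %), PhMe, 60 °C, then 90 °C until the ring B ether is consumed
Reagents that add atoms: none
Why: Eu(fod)3 binds the C4 carbonyl/O5 pair of ring A and the O3'/O4' pair of ring B and so lowers the barrier of two concerted chair-like [3,3] shifts that run independently in one flask (written with ring A first, as expected at the lower temperature). On ring A the prenyl ether gives the C6 dienone 18, whose 1,1-dimethylallyl group is relayed by a Cope [3,3] shift to C8 (19) before tautomerisation to the chelated 5-phenol 20, so the group arrives at C8 as a normal prenyl after two allyl inversions. On ring B the tertiary allyl ether shifts directly to C2' (21) with one inversion and tautomerises to the 3'-phenol, again as a normal prenyl group. The closest known reactions are the lanthanide-catalysed Claisen–Cope (para-Claisen) rearrangement of 5-O-prenylflavanones and the aromatic Claisen rearrangement of aryl 1,1-dimethylallyl ethers; no ring is closed and no stereocentre is formed, and the neutral aprotic medium should leave the base-labile C2 centre untouched. The selectivity needed is C8 over C6 on ring A, secured by the catalyst and the 7-alkoxy group, which make the Cope relay faster than enolisation of 18, and C2' on ring B, secured because C4', the other ortho position of O3', carries the MOM ether, so a shift there is unproductive and reversible.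

Step 11
Reactants: 22 bis-C-prenyl diphenol (2S)-5-hydroxy-2-[3-hydroxy-4-(methoxymethoxy)-2-(3-methylbut-2-enyl)phenyl]-7-(methoxymethoxy)-8-(3-methylbut-2-enyl)chroman-4-one
Product: 23 methyl ether (2S)-5-hydroxy-2-[3-methoxy-4-(methoxymethoxy)-2-(3-methylbut-2-enyl)phenyl]-7-(methoxymethoxy)-8-(3-methylbut-2-enyl)chroman-4-one
Conditions: TMSCHN2 (2 M in hexanes, 1.5 equiv), i-Pr2NEt (1.5 equiv), MeCN/MeOH 9:1, 0 °C → rt
Reagents that add atoms: trimethylsilyldiazomethane, C[Si](C)(C)C=[N+]=[N-]
Why: The free 3'-phenol should be O-methylated by the methyldiazonium species generated from TMSCHN2 and methanol (Aoyama–Shioiri phenol methylation), whereas the 5-OH hydrogen-bonded to the C4 carbonyl is far less reactive and the weak amine base is not strong enough to open the flavanone ring, so C2 keeps its configuration.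

Step 12
Reactants: 23 methyl ether (2S)-5-hydroxy-2-[3-methoxy-4-(methoxymethoxy)-2-(3-methylbut-2-enyl)phenyl]-7-(methoxymethoxy)-8-(3-methylbut-2-enyl)chroman-4-one
Product: 24 target (2S)-5,7-dihydroxy-2-[4-hydroxy-3-methoxy-2-(3-methylbut-2-enyl)phenyl]-8-(3-methylbut-2-enyl)chroman-4-one
Conditions: 3 M aq. HCl/MeOH 1:5, 45 °C, monitored and stopped at full conversion
Reagents that add atoms: none
Why: Acid-catalysed transacetalisation of the two aryl MOM acetals to methanol should release the 7- and 4'-phenols (standard MOM cleavage on prenylated flavanones), the moderate temperature keeping the prenyl alkenes from adding the neighbouring phenol or solvent and leaving C2, which is stable to dilute acid, unchanged.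

Compound list
1 | 2,4,6-trihydroxyacetophenone | CC(=O)c1c(O)cc(O)cc1O | starting material
2 | 1-[2,6-dihydroxy-4-(methoxymethoxy)phenyl]ethanone | CC(=O)c1c(O)cc(OCOC)cc1O | intermediate
3 | prenyl bromide (1-bromo-3-methylbut-2-ene) | CC(C)=CCBr | starting material
4 | 1-[2-hydroxy-4-(methoxymethoxy)-6-(3-methylbut-2-enyloxy)phenyl]ethanone | CC(=O)c1c(O)cc(OCOC)cc1OCC=C(C)C | intermediate
5 | (E)-3-(dimethylamino)-1-[2-hydroxy-4-(methoxymethoxy)-6-(3-methylbut-2-enyloxy)phenyl]prop-2-en-1-one | CN(C)/C=C/C(=O)c1c(O)cc(OCOC)cc1OCC=C(C)C | intermediate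
6 | 7-(methoxymethoxy)-5-(3-methylbut-2-enyloxy)-4H-chromen-4-one | O=C1C=COc2cc(OCOC)cc(OCC=C(C)C)c12 | intermediate
7 | 5-bromosalicylaldehyde (5-bromo-2-hydroxybenzaldehyde) | O=Cc1cc(Br)ccc1O | starting material
8 | 5-bromo-2-(methoxymethoxy)benzaldehyde | COCOc1ccc(Br)cc1C=O | intermediate
9 | 5-bromo-2-(methoxymethoxy)phenyl formate | O=COc1cc(Br)ccc1OCOC | intermediate
10 | 5-bromo-2-(methoxymethoxy)phenol | Oc1cc(Br)ccc1OCOC | intermediate
11 | 3-chloro-3-methylbut-1-yne (commercial tertiary chloride of 2-methylbut-3-yn-2-ol) | C#CC(C)(C)Cl | starting material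
12 | 4-bromo-1-(methoxymethoxy)-2-(2-methylbut-3-yn-2-yloxy)benzene | C#CC(C)(C)Oc1cc(Br)ccc1OCOC | intermediate
13 | 4-bromo-1-(methoxymethoxy)-2-(2-methylbut-3-en-2-yloxy)benzene | C=CC(C)(C)Oc1cc(Br)ccc1OCOC | intermediate
14 | [4-(methoxymethoxy)-3-(2-methylbut-3-en-2-yloxy)phenyl]lithium | [Li]c1ccc(OCOC)c(OC(C)(C)C=C)c1 | intermediate
15 | lithium triisopropoxy[4-(methoxymethoxy)-3-(2-methylbut-3-en-2-yloxy)phenyl]borate | [Li+].CC(C)O[B-](OC(C)C)(OC(C)C)c1ccc(OCOC)c(OC(C)(C)C=C)c1 | intermediate
16 | [4-(methoxymethoxy)-3-(2-methylbut-3-en-2-yloxy)phenyl]boronic acid | OB(O)c1ccc(OCOC)c(OC(C)(C)C=C)c1 | intermediate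
17 | (2S)-7-(methoxymethoxy)-2-[4-(methoxymethoxy)-3-(2-methylbut-3-en-2-yloxy)phenyl]-5-(3-methylbut-2-enyloxy)chroman-4-one | C=CC(C)(C)Oc1c(OCOC)ccc([C@@H]2CC(=O)c3c(OCC=C(C)C)cc(OCOC)cc3O2)c1 | intermediate
18 | (2S)-7-(methoxymethoxy)-2-[4-(methoxymethoxy)-3-(2-methylbut-3-en-2-yloxy)phenyl]-6-(2-methylbut-3-en-2-yl)-2,3-dihydro-4H-chromene-4,5(6H)-dione (C6 configuration undefined) | C=CC(C)(C)Oc1c(OCOC)ccc([C@@H]2CC(=O)C3=C(O2)C=C(OCOC)C(C(C)(C)C=C)C3=O)c1 | intermediate
19 | (2S)-7-(methoxymethoxy)-2-[4-(methoxymethoxy)-3-(2-methylbut-3-en-2-yloxy)phenyl]-8-(3-methylbut-2-enyl)-2,3-dihydro-4H-chromene-4,5(8H)-dione (C8 configuration undefined) | C=CC(C)(C)Oc1c(OCOC)ccc([C@@H]2CC(=O)C3=C(O2)C(CC=C(C)C)C(OCOC)=CC3=O)c1 | intermediate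
20 | (2S)-5-hydroxy-7-(methoxymethoxy)-2-[4-(methoxymethoxy)-3-(2-methylbut-3-en-2-yloxy)phenyl]-8-(3-methylbut-2-enyl)chroman-4-one | C=CC(C)(C)Oc1c(OCOC)ccc([C@@H]2CC(=O)c3c(O)cc(OCOC)c(CC=C(C)C)c3O2)c1 | intermediate
21 | (2S)-5-hydroxy-7-(methoxymethoxy)-2-[4-(methoxymethoxy)-6-(3-methylbut-2-enyl)-5-oxocyclohexa-1,3-dien-1-yl]-8-(3-methylbut-2-enyl)chroman-4-one (ring B sp3 carbon undefined) | O=C1C(OCOC)=CC=C([C@@H]2CC(=O)c3c(O)cc(OCOC)c(CC=C(C)C)c3O2)C1CC=C(C)C | intermediate
22 | (2S)-5-hydroxy-2-[3-hydroxy-4-(methoxymethoxy)-2-(3-methylbut-2-enyl)phenyl]-7-(methoxymethoxy)-8-(3-methylbut-2-enyl)chroman-4-one | Oc1c(OCOC)ccc([C@@H]2CC(=O)c3c(O)cc(OCOC)c(CC=C(C)C)c3O2)c1CC=C(C)C | intermediate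
23 | (2S)-5-hydroxy-2-[3-methoxy-4-(methoxymethoxy)-2-(3-methylbut-2-enyl)phenyl]-7-(methoxymethoxy)-8-(3-methylbut-2-enyl)chroman-4-one | COc1c(OCOC)ccc([C@@H]2CC(=O)c3c(O)cc(OCOC)c(CC=C(C)C)c3O2)c1CC=C(C)C | intermediate
24 | (2S)-5,7-dihydroxy-2-[4-hydroxy-3-methoxy-2-(3-methylbut-2-enyl)phenyl]-8-(3-methylbut-2-enyl)chroman-4-one | COc1c(O)ccc([C@@H]2CC(=O)c3c(O)cc(O)c(CC=C(C)C)c3O2)c1CC=C(C)C | target

Total step count: 12. Longest linear sequence: 9 steps (steps 4–12, from 7); the ring A branch (steps 1–3) joins at step 9.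

Steps most likely to fail

Step 10. The tertiary allyl group may be lost from O3' by Lewis-acid ionisation instead of migrating. The C6 dienone may enolise before the Cope relay, leaving a branched C6 group. The freed 3'-phenol may add across the new 2'-prenyl alkene. The fallback separates the two rearrangements and sets out from 13, returning at 23. Heating 13 alone (PhMe, 110 °C) should effect the ring B Claisen shift before any stereocentre exists and give 3-bromo-6-(methoxymethoxy)-2-(3-methylbut-2-enyl)phenol F1. O-Methylation (MeI, K2CO3, acetone) then gives 1-bromo-3-methoxy-4-(methoxymethoxy)-2-(3-methylbut-2-enyl)benzene F2. Bromine–lithium exchange and borylation as in step 8 lead through [3-methoxy-4-(methoxymethoxy)-2-(3-methylbut-2-enyl)phenyl]lithium F3 and lithium triisopropoxy[3-methoxy-4-(methoxymethoxy)-2-(3-methylbut-2-enyl)phenyl]borate F4 to [3-methoxy-4-(methoxymethoxy)-2-(3-methylbut-2-enyl)phenyl]boronic acid F5. Conjugate arylation of chromone 6 as in step 9 gives (2S)-2-[3-methoxy-4-(methoxymethoxy)-2-(3-methylbut-2-enyl)phenyl]-7-(methoxymethoxy)-5-(3-methylbut-2-enyloxy)chroman-4-one F6. A single Eu(fod)3-catalysed Claisen–Cope shift on ring A (PhMe, 60 °C), the directly precedented half of the key step, should then give 23, replacing steps 8–11.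

Step 9. The electron-rich chromone with its peri alkoxy group may insert slowly, the boronic acid may protodeboronate, or facial selectivity may be insufficient. The fallback is a chalcone route with chromatographic resolution; it sets out from 13 and 4 and returns at 17. Aryllithium 14, made from 13 as in step 8, is quenched with DMF to give, through lithium (dimethylamino)[4-(methoxymethoxy)-3-(2-methylbut-3-en-2-yloxy)phenyl]methanolate F7, 4-(methoxymethoxy)-3-(2-methylbut-3-en-2-yloxy)benzaldehyde F8. Claisen–Schmidt condensation with 4 (KOH, EtOH, rt) should give (E)-1-[2-hydroxy-4-(methoxymethoxy)-6-(3-methylbut-2-enyloxy)phenyl]-3-[4-(methoxymethoxy)-3-(2-methylbut-3-en-2-yloxy)phenyl]prop-2-en-1-one F9. NaOAc in EtOH at 60 °C closes it by oxa-Michael addition to racemic 7-(methoxymethoxy)-2-[4-(methoxymethoxy)-3-(2-methylbut-3-en-2-yloxy)phenyl]-5-(3-methylbut-2-enyloxy)chroman-4-one F10. Preparative HPLC on a polysaccharide chiral stationary phase then supplies 17, and the unwanted antipode is returned to F10 by the same base-mediated ring opening and closure.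

Step 12. Under protic acid the 7-OH may cyclise onto the C8 prenyl alkene, or methanol or water may add to either prenyl group. The fallback is a silyl-exchange deprotection under buffered aprotic conditions, from 23 to 24. TMSOTf with 2,2'-bipyridyl (CH2Cl2, 0 °C) converts aryl MOM ethers into aryl trimethylsilyl ethers and should give (2S)-2-[3-methoxy-2-(3-methylbut-2-enyl)-4-(trimethylsilyloxy)phenyl]-8-(3-methylbut-2-enyl)-5,7-bis(trimethylsilyloxy)chroman-4-one F11. This is hydrolysed at neutral pH (H2O/MeOH, rt) to 24.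

Further compounds
F1 | step 10 | 3-bromo-6-(methoxymethoxy)-2-(3-methylbut-2-enyl)phenol | Oc1c(CC=C(C)C)c(Br)ccc1OCOC
F2 | step 10 | 1-bromo-3-methoxy-4-(methoxymethoxy)-2-(3-methylbut-2-enyl)benzene | COc1c(CC=C(C)C)c(Br)ccc1OCOC
F3 | step 10 | [3-methoxy-4-(methoxymethoxy)-2-(3-methylbut-2-enyl)phenyl]lithium | [Li]c1ccc(OCOC)c(OC)c1CC=C(C)C
F4 | step 10 | lithium triisopropoxy[3-methoxy-4-(methoxymethoxy)-2-(3-methylbut-2-enyl)phenyl]borate | [Li+].CC(C)O[B-](OC(C)C)(OC(C)C)c1ccc(OCOC)c(OC)c1CC=C(C)C
F5 | step 10 | [3-methoxy-4-(methoxymethoxy)-2-(3-methylbut-2-enyl)phenyl]boronic acid | OB(O)c1ccc(OCOC)c(OC)c1CC=C(C)C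
F6 | step 10 | (2S)-2-[3-methoxy-4-(methoxymethoxy)-2-(3-methylbut-2-enyl)phenyl]-7-(methoxymethoxy)-5-(3-methylbut-2-enyloxy)chroman-4-one | COc1c(OCOC)ccc([C@@H]2CC(=O)c3c(OCC=C(C)C)cc(OCOC)cc3O2)c1CC=C(C)C
F7 | step 9 | lithium (dimethylamino)[4-(methoxymethoxy)-3-(2-methylbut-3-en-2-yloxy)phenyl]methanolate | [Li+].CN(C)C([O-])c1ccc(OCOC)c(OC(C)(C)C=C)c1
F8 | step 9 | 4-(methoxymethoxy)-3-(2-methylbut-3-en-2-yloxy)benzaldehyde | O=Cc1ccc(OCOC)c(OC(C)(C)C=C)c1
F9 | step 9 | (E)-1-[2-hydroxy-4-(methoxymethoxy)-6-(3-methylbut-2-enyloxy)phenyl]-3-[4-(methoxymethoxy)-3-(2-methylbut-3-en-2-yloxy)phenyl]prop-2-en-1-one | C=CC(C)(C)Oc1cc(/C=C/C(=O)c2c(O)cc(OCOC)cc2OCC=C(C)C)ccc1OCOC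
F10 | step 9 | racemic 7-(methoxymethoxy)-2-[4-(methoxymethoxy)-3-(2-methylbut-3-en-2-yloxy)phenyl]-5-(3-methylbut-2-enyloxy)chroman-4-one | C=CC(C)(C)Oc1c(OCOC)ccc(C2CC(=O)c3c(OCC=C(C)C)cc(OCOC)cc3O2)c1
F11 | step 12 | (2S)-2-[3-methoxy-2-(3-methylbut-2-enyl)-4-(trimethylsilyloxy)phenyl]-8-(3-methylbut-2-enyl)-5,7-bis(trimethylsilyloxy)chroman-4-one | COc1c(O[Si](C)(C)C)ccc([C@@H]2CC(=O)c3c(O[Si](C)(C)C)cc(O[Si](C)(C)C)c(CC=C(C)C)c3O2)c1CC=C(C)C
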